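3 questions stand on this flask, and the earlier runs hold one level that bears on them.

| flask | substrate | reagent in the second phase | remark | time | volume of the second phase over the first |
|---|---|---|---|---|---|
| dusk | 0.050 M | 0.50 equiv | run made earlier |  |  |
| noon | 0.050 M | 0.75 equiv | run made earlier |  |  |
| spring | 0.075 M | 1 equiv | run made earlier |  |  |
| flask | 0.050 M | 1.00 equiv |  | 2.5 h | 0.50 |

- target at 2.5 h, in percent of the substrate charged
- the change that raises the amount of target at 2.5 h, in percent of the substrate charged most ("none" if none brings more than 2 percentage points) (eta / beta / none)
- amount of target at 2.5 h, in percent of the substrate charged, after beta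

- in the second phase: reagent in the second phase; everything else is in the first
- charges count per volume of the first phase; a concentration in a rate is the amount of a species over the volume of its own phase; every rate counts per litre of the first phase
- the earlier runs hold the two phases in the same ratio of volumes as the flask asked about

| run | time / min | target / % |
|---|---|---|
| dusk | 15.0 | 1.8 |
| dusk | 30.0 | 2.6 |
| dusk | 50.0 | 3.9 |
| dusk | 60.0 | 4.1 |
| dusk | 80.0 | 4.8 |
| dusk | 90.0 | 4.8 |
| noon | 8.00 | 1.0 |
| noon | 12.0 | 1.3 |
| noon | 20.0 | 2.7 |
| noon | 30.0 | 4.1 |
| noon | 50.0 | 5.2 |
| noon | 90.0 | 6.0 |
| spring | 20.0 | 4.8 |
| spring | 40.0 | 7.8 |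
| spring | 50.0 | 8.3 |
| spring | 80.0 | 8.9 |
| spring | 90.0 | 9.0 |

(readings scatter by 0.3 percentage points)

The last reading of each run, taken over the equivalents of reagent in the second phase charged, makes a small table of three rows, each giving the share of the reagent's charge standing as target. The proportional case is the zero of this scale: if late target follows the reagent charged, the rows agree. The dusk row gives 9.60 % per equivalent, with a scatter of 0.6 percentage points. The noon row is lower at 8.00 %, with a scatter of 0.4 points. The spring row, with 1.50 times the substrate of the dusk run, falls between them at 9.00 %, so the extra substrate shows no step. Their mean, 8.87 %, is the level per equivalent.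

The reckoning made here multiplies that level by the flask's 1.00 equiv and gets 8.87 % at 2.5 h. Eta doubles this, a gain of 8.9 points, which is over the 2 points margin. A transfer coefficient sets a pace, and the dusk run lies flat from 4.8 % to 4.8 % at its end, so this reckoning leaves the flask at the same level after beta.

The forecast gives 8.7 %, eta and 15.5 %, on the ground that “That suggests slow transfer out of the second phase, followed by fast capture”. It parts from the reckoning above on the third number.

The flask gives 8.94 %, its best change is eta with a gain of 5.5 points, and after beta it holds 8.97 %.

    substrate + reagent in the reaction phase → target (k = 8.64 L mol⁻¹ h⁻¹)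
    substrate + target → side product (k = 22.8 L mol⁻¹ h⁻¹)
    reagent in the reaction phase + target → over-reaction product (k = 4.82 L mol⁻¹ h⁻¹)
    reagent in the reaction phase ⇌ reagent in the second phase, rate k4*([reagent in the reaction phase] - [reagent in the second phase]/K4) per volume of the first phase (partition coefficient = 3.18, kL = 9.77 h⁻¹)
    reagent in the reaction phase + target → over-reacted product (k = 4.86 L mol⁻¹ h⁻¹)

Half of the crossing of the reagent up to 2.5 h is done by 0.0810 h, and its slowness makes no difference, so beta adds 0.03 points. The reaction of substrate + target to side product has the largest single effect on the flask: without it the flask would read 23.2 % instead of 8.94 %. The level 8.87 % per equivalent stands 0.069 points below the flask at 2.5 h, but the neighbour with 0.013 M of substrate, at the same equivalents and time, reads 6.46 % against the 8.87 % that the level gives.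

All runs are calculated with constants of no real substance; scatter was added.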